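## Analysis of the target

The target (19) is a trans-2-aryl-3-methyl-2,3-dihydro-1-benzofuran of the neolignan type. Ring A, the benzo ring, carries a methoxy group at C7 (next to the ring oxygen O1) and an (E)-prop-1-enyl group at C5 (para to O1). C2 carries ring B, a 3-hydroxy-4,5-dimethoxyphenyl group, and C3 carries a methyl group. C2 and C3 are the only stereocentres, both S and adjacent, with ring B and the methyl group on opposite faces of the five-membered ring. No other stereocentre exists from which they could be induced, so absolute control must come from a catalyst or reagent.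

The sensitive groups are three. The propenyl group is an electron-rich styrene that tolerates neither acid, oxidative cleavage nor hydrogenation and must keep its E geometry. The C2–O1 bond is a benzylic ether that can ionise under strong acid. The single free phenol at C3' must be kept distinct from four ether oxygens. The difficulty is therefore to set the trans C2/C3 pair in absolute terms and to bring in the propenyl group and the free phenol late.

The strategy rests on one feature: C2 and C3 are the two furan carbons of a benzofuran, and each has gained exactly one carbon group (C1' of ring B at C2, the methyl carbon at C3), trans to one another. The target can thus be read as a flat, achiral 5,7-disubstituted benzofuran across whose C2=C3 bond two carbon groups have been added anti.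

## Retrosynthetic reasoning

**C5–propenyl bond (19 ⇒ 17 + 18).** The bond between C5 of ring A and the propenyl group is cut first, because the propenylarene is the most fragile function and would not survive oxidative alkene cleavage or acid. It is made in the last step by Suzuki–Miyaura coupling of the aryl chloride 17 with the (E)-alkenylboronic ester 18. Chlorine is the placeholder at C5 because it is inert to the lithiation and to the palladium catalyst of the key step, yet can be activated later by an electron-rich phosphine ligand.

**Ring B phenol (17 ⇒ 16).** The C3' hydroxyl is carried as a methoxymethyl ether. This group tolerates organolithium chemistry, fluoride, periodate and heating, and it is removed by acid in 16, one step before the acid-sensitive propenyl group arrives.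

**C3 methyl group (16 ⇒ 15 ⇒ 14).** The key reaction needs an allyl electrophile, so the C3 substituent arrives as an allyl group and is trimmed by two carbons. The methyl C–H bond of 16 is traced to the formyl group of aldehyde 15 (decarbonylation), and 15 to the terminal alkene of 14 (oxidative cleavage). The C3–CH2 bond made in the key step is the C3–CH3 bond of the target. C3 is β, not α, to the carbonyl of 15, so it cannot epimerise.

**C2–H bond (14 ⇒ 13).** The hydrogen at C2 replaces a boronic ester group. Protodeboronation with retention places hydrogen where boron was, cis to the C3 substituent, which leaves ring B trans to it.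

**Key disconnection (13 ⇒ 6 + 9 + 10).** The bonds C2–C1' and C3–CH2(allyl) are cut together. This leads back to the aromatic benzofuran 6, the ring B boronic ester 9 and allyl acetate 10, by way of the 2-lithio compound 11 and the boron ate complex 12. The cut is made here because both stereocentres vanish into an achiral heteroarene and the two aromatic halves are joined convergently. No ring has to be closed, since the ring exists already. The forward reaction must achieve selective metalation of 6 at C2, attack of an allyl electrophile generated from 10 on palladium at C3 from one face only, and migration of ring B from boron to C2 on the opposite face.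

**Benzofuran 6 (6 ⇒ 5 ⇒ 1 + 2).** The furan ring is taken apart at O1–C2 and C2=C3. The acid 5 loses CO2 to give 6, and 5 arises from the salicylaldehyde 1 and the bromoacetate 2 by O-alkylation (3), intramolecular aldol condensation (4) and saponification. The aldehyde carbon of 1 becomes C3, and the chlorine and methoxy group of 1 are already at the positions that become C5 and C7.

**Boronic ester 9 (9 ⇒ 8 ⇒ 7).** The C–B bond is cut back to a C–H bond of the protected phenol 8, made from 7. In 8 only one aromatic C–H has no ortho substituent, and it is the one that must become C1' of ring B, so a sterically governed C–H borylation needs no halogen and no directing group.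

## Alternatives that were turned down

**Alternative 1:** Ring A itself is disconnected at C7a–C3a, C4–C5 and C5–C6. The precursor is the chromium carbene complex A2, (CO)5Cr=C(OR)(C(OMe)=CH2), whose alkoxy group R is the C2–C3 unit bearing ring B, the methyl group and a terminal alkyne. On heating, a Dötz benzannulation (alkyne insertion, CO insertion, electrocyclisation) would close the dihydrofuran ring and ring A together and give the C5 phenol A1.
- For it: two rings and three C–C bonds form in one step. The oxygen pattern of ring A follows from the mechanism, with the C5 hydroxyl as a handle for the propenyl group through its triflate. No stereocentre is formed in the key step, so on stereochemical safety of the key step this alternative is stronger than step 5.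
- Against it: both stereocentres must be built in an open chain beforehand by a separate asymmetric propargylation. A secondary benzylic alkoxide must be attached to the carbene carbon by alkoxy exchange, and that benzylic C–O bond, next to a strongly electron-withdrawing carbene carbon, is prone to ionise or eliminate at the benzannulation temperature. The two-atom tether forces the substituted alkyne carbon to bond to the carbene carbon, against the normal steric preference and through a strained five-membered arrangement, which favours cyclisation without CO insertion. Chromium is stoichiometric. A1 is an air-sensitive p-alkoxyphenol, and triflation, coupling and desilylation still follow.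
- Comparison: the sequence is linear and about three steps longer than the chosen one. The chosen route offers catalysis, convergence from two simple arenes and both stereocentres from one catalytic step, at the price of a key step without direct precedent.

**Alternative 2:** The C3–C3a bond is traced to a 1,2-aryl shift. The precursor is the enantiopure flavanone A4. A trivalent iodine oxidant with acid in an orthoester would functionalise the enol ether at C3, whereupon the ring A carbon migrates from the carbonyl carbon to C3. The pyranone contracts to the dihydrofuran and the former carbonyl carbon remains at C3 as the methyl ester of A3, trans to ring B.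
- For it: this ring contraction is established chemistry with a dependable trans outcome, and the single stereocentre of A4 controls C3. On precedent for the key step this alternative is clearly stronger than the chosen one.
- Against it: A4 can racemise by reversible ring opening to the chalcone under acid or base. Ring B is a trialkoxyphenyl group, so the electrophilic iodine reagent can attack it, and the competing channels of this oxidation (migration of the 2-aryl group to give the isoflavone, dehydrogenation to the flavone) gain weight with electron-rich 2-aryl groups. The ester of A3 needs three steps to reach a methyl group (reduction, sulfonylation, hydride displacement), against two for the allyl group of 13. The benzyl ether cannot be hydrogenolysed once the propenyl group is present, and before that the aryl bromide is at risk.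
- Comparison: the sequence is linear and about three steps longer. The chosen route makes both bonds and both stereocentres in the enantioselective step and never exposes a stereocentre to epimerising conditions.

**Alternative 3:** C2 is inserted as a one-carbon unit between C3 and ring B, so the bonds C2–C3 and C2–C1' are cut. In a Matteson homologation, a dichloromethyl carbenoid adds to the boron of the secondary benzylic boronic ester A6, and the C3 carbon shifts to the new carbon with loss of chloride under control of the chiral diol. The ring B arylmagnesium bromide A7 then displaces the second chloride by another 1,2-shift and gives the open-chain boronic ester A5 (syn).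
- For it: every reaction is well precedented, both shifts are stereospecific, and the C2-symmetric diol gives reagent control. On predictability of the stereochemistry this alternative is stronger than step 5.
- Against it: the chain is open, so C3 must first be set in A6 by a separate asymmetric step on an ortho-substituted ring A precursor, where selectivity tends to suffer. The chiral diol is stoichiometric, the carbenoid needs about −100 °C, and the resident C3 centre and the diol may be mismatched. After A5 the C–B bond must still be oxidised, the ring A phenol released (its methoxymethyl ether cannot be distinguished from the one on ring B, so the protecting groups need redesign) and the ring closed with inversion at a benzylic carbinol that can leak into an ionising pathway.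
- Comparison: roughly twelve steps result. The chosen route avoids ring closure and open-chain intermediates altogether and uses a catalytic source of chirality.

Key step: step 5

Assumption: the sense of induction of BINAP for a benzofuran-derived boronate cannot be deduced safely from the indole case; BINAP in step 5 stands for whichever enantiomer a model run shows to give the (2S,3S) product.
Assumption: compounds 1, 2, 7, 10 and 18 are taken as commercial.

## Route

Step 1
Reactants: 1 5-chloro-2-hydroxy-3-methoxybenzaldehyde; 2 ethyl bromoacetate
Product: 5 5-chloro-7-methoxy-1-benzofuran-2-carboxylic acid, via ethyl aryloxyacetate 3 (not isolated), via ethyl benzofuran-2-carboxylate 4 (not isolated)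
Conditions: K2CO3, DMF, 90 °C; then 2 M NaOH (aq), 60 °C; then HCl to pH 2
Reagents that add atoms: sodium hydroxide, [Na+].[OH-] (hydroxyl oxygen of the acid)
Why: Williamson O-alkylation of the phenoxide by 2, then intramolecular aldol condensation of the ester enolate onto the ortho formyl group with loss of water (the classical benzofuran-2-carboxylate annulation), then saponification in the same pot. The aryl chloride and the methyl ether are inert to carbonate and hydroxide.

Step 2
Reactants: 5 5-chloro-7-methoxy-1-benzofuran-2-carboxylic acid
Product: 6 5-chloro-7-methoxy-1-benzofuran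
Conditions: Cu powder, quinoline, 200 °C
Reagents that add atoms: none
Why: Copper-mediated protodecarboxylation of a heteroaryl-2-carboxylic acid; the copper carboxylate loses CO2 to an ArCu intermediate that is protonated. An aryl chloride does not react with copper under these ligand-free conditions.

Step 3
Reactants: 7 2,3-dimethoxyphenol
Product: 8 1,2-dimethoxy-3-(methoxymethoxy)benzene
Conditions: MOMCl, iPr2NEt, CH2Cl2, 0 °C to rt
Reagents that add atoms: chloromethyl methyl ether, COCCl
Why: O-alkylation of the phenol by the reactive α-chloro ether under amine base. The methoxymethyl ether tolerates every later step up to the acid of step 9.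

Step 4
Reactants: 8 1,2-dimethoxy-3-(methoxymethoxy)benzene
Product: 9 2-[3-(methoxymethoxy)-4,5-dimethoxyphenyl]-4,4,5,5-tetramethyl-1,3,2-dioxaborolane
Conditions: [Ir(OMe)(cod)]2 (1.5 mol %), dtbpy (3 mol %), B2pin2 (1.0 equiv), THF, 80 °C
Reagents that add atoms: bis(pinacolato)diboron, CC1(C)OB(OC1(C)C)B1OC(C)(C)C(C)(C)O1
Why: Iridium-catalysed aromatic C–H borylation is governed by sterics. C5 of 8 is the only C–H without an ortho substituent (C4 and C6 each lie next to an alkoxy group), so the Ir(dtbpy)(Bpin)3 species should borylate there alone.

Step 5
Reactants: 6 5-chloro-7-methoxy-1-benzofuran; 9 2-[3-(methoxymethoxy)-4,5-dimethoxyphenyl]-4,4,5,5-tetramethyl-1,3,2-dioxaborolane; 10 allyl acetate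
Product: 13 (2S,3S)-3-allyl-5-chloro-7-methoxy-2-[3-(methoxymethoxy)-4,5-dimethoxyphenyl]-2-(4,4,5,5-tetramethyl-1,3,2-dioxaborolan-2-yl)-2,3-dihydro-1-benzofuran, via 2-lithiobenzofuran 11 (not isolated), via lithium boronate 12 (not isolated)
Conditions: n-BuLi (1.05 equiv), THF, −78 °C; 9 (1.0 equiv), −78 to 0 °C; then Pd2(dba)3 (2.5 mol %), BINAP (6 mol %, its enantiomer chosen for the (2S,3S) product), 10 (1.5 equiv), THF, rt
Reagents that add atoms: none
Why: Proposed new method: deprotonation of 6 at C2, its most acidic C–H bond, gives 11, which adds to the boron of 9 to form the tetracoordinate boronate 12; the C2=C3 enol ether π bond of 12, made electron-rich by the anionic boron, attacks a terminal carbon of the cationic complex [Pd(C3H5)(BINAP)]+ (from zerovalent palladium and 10) through C3, while ring B shifts from boron to C2 as positive charge builds up there. The nearest established reaction type is the three-component coupling of 2-lithiated indoles, boronic esters and allylic acetates under Pd2(dba)3/chiral bisphosphine catalysis, in which C3 allylation drives a 1,2-shift from boron to C2 and gives trans-2,3-disubstituted indolines with boron at C2; a benzofuran-2-yl boronate is its oxygen analogue, with a less nucleophilic C3. No ring is closed: the furan ring only gives up its aromaticity, and the bonds C3–CH2 and C2–C1' are formed. C3 is set by the chiral bisphosphine on palladium, which differentiates the two faces of the planar benzofuran in the outer-sphere attack on the allyl ligand. C2 is set relative to C3 by the stereoelectronics of the 1,2-shift, ring B migrating anti to the incoming allyl group, so that aryl and allyl end up trans and boron cis to allyl. The step needs C3 allylation with migration to outrun direct boron-to-palladium transmetalation (plain allyl–aryl coupling); the bidentate ligand and the absence of added base favour the outer-sphere path, and the electron-rich ring B is a good migrating group whereas the pinacol oxygens are not. The C5 chloride is spared because zerovalent Pd(BINAP) does not insert into aryl chlorides at room temperature, and at −78 °C C2–H is deprotonated in preference to C6–H or lithium–chlorine exchange.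

Step 6
Reactants: 13 (2S,3S)-3-allyl-5-chloro-7-methoxy-2-[3-(methoxymethoxy)-4,5-dimethoxyphenyl]-2-(4,4,5,5-tetramethyl-1,3,2-dioxaborolan-2-yl)-2,3-dihydro-1-benzofuran
Product: 14 (2S,3S)-3-allyl-5-chloro-7-methoxy-2-[3-(methoxymethoxy)-4,5-dimethoxyphenyl]-2,3-dihydro-1-benzofuran
Conditions: CsF (1.5 equiv), H2O (1.1 equiv), 1,4-dioxane, 45 °C
Reagents that add atoms: none
Why: Fluoride adds to boron, and the ate complex of this tertiary benzylic boronic ester is protonated by water at carbon on the face that boron leaves (stereoretentive protodeboronation, as established for tertiary benzylic pinacol boronates). Hydrogen thus takes the place of boron cis to the C3 allyl group, which leaves ring B trans to it and fixes C2 as S.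

Step 7
Reactants: 14 (2S,3S)-3-allyl-5-chloro-7-methoxy-2-[3-(methoxymethoxy)-4,5-dimethoxyphenyl]-2,3-dihydro-1-benzofuran
Product: 15 2-[(2S,3S)-5-chloro-7-methoxy-2-[3-(methoxymethoxy)-4,5-dimethoxyphenyl]-2,3-dihydro-1-benzofuran-3-yl]acetaldehyde
Conditions: OsO4 (2 mol %), NaIO4 (4 equiv), 2,6-lutidine, 1,4-dioxane/H2O 3:1, rt
Reagents that add atoms: sodium periodate, [Na+].[O-]I(=O)(=O)=O (terminal oxidant and source of the carbonyl oxygen by way of osmium tetroxide, O=[Os](=O)(=O)=O)
Why: Lemieux–Johnson oxidation: catalytic OsO4 dihydroxylates the only alkene, and NaIO4 cleaves the diol and reoxidises osmium, with 2,6-lutidine suppressing over-oxidation. The phenol is protected, and C3 is β to the new carbonyl, so it cannot epimerise by enolisation.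

Step 8
Reactants: 15 2-[(2S,3S)-5-chloro-7-methoxy-2-[3-(methoxymethoxy)-4,5-dimethoxyphenyl]-2,3-dihydro-1-benzofuran-3-yl]acetaldehyde
Product: 16 (2S,3S)-5-chloro-7-methoxy-2-[3-(methoxymethoxy)-4,5-dimethoxyphenyl]-3-methyl-2,3-dihydro-1-benzofuran
Conditions: RhCl(PPh3)3 (1.1 equiv), toluene, 110 °C
Reagents that add atoms: none
Why: Tsuji–Wilkinson decarbonylation: the aldehyde C–H bond adds to monovalent rhodium, CO is extruded onto the metal and C–H reductive elimination turns CH2CHO into CH3 without touching either stereocentre. A primary aldehyde reacts at moderate temperature, and the aryl chloride does not add to rhodium under these conditions.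

Step 9
Reactants: 16 (2S,3S)-5-chloro-7-methoxy-2-[3-(methoxymethoxy)-4,5-dimethoxyphenyl]-3-methyl-2,3-dihydro-1-benzofuran
Product: 17 5-[(2S,3S)-5-chloro-7-methoxy-3-methyl-2,3-dihydro-1-benzofuran-2-yl]-2,3-dimethoxyphenol
Conditions: conc. HCl (2 equiv), MeOH/THF, 40 °C
Reagents that add atoms: none
Why: Acid-catalysed acetal exchange with methanol cleaves the aryl methoxymethyl ether. It is done before the propenyl group is present, so no acid-sensitive styrene is exposed, and dilute acid at 40 °C should not ionise the C2–O1 bond.

Step 10
Reactants: 17 5-[(2S,3S)-5-chloro-7-methoxy-3-methyl-2,3-dihydro-1-benzofuran-2-yl]-2,3-dimethoxyphenol; 18 4,4,5,5-tetramethyl-2-[(E)-prop-1-en-1-yl]-1,3,2-dioxaborolane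
Product: 19 5-[(2S,3S)-7-methoxy-3-methyl-5-[(E)-prop-1-en-1-yl]-2,3-dihydro-1-benzofuran-2-yl]-2,3-dimethoxyphenol
Conditions: Pd(OAc)2 (3 mol %), SPhos (6 mol %), K3PO4 (3 equiv), 1,4-dioxane/H2O 5:1, 90 °C
Reagents that add atoms: none
Why: Suzuki–Miyaura coupling: the electron-rich dialkylbiarylphosphine lets zerovalent palladium insert into the C5–Cl bond, and transmetalation of the alkenylboronate and reductive elimination proceed with retention of the E geometry. The free phenol is carried as its phosphate-buffered phenoxide, and neither stereocentre is involved.

## Compound list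

1 | 5-chloro-2-hydroxy-3-methoxybenzaldehyde | O=Cc1cc(Cl)cc(OC)c1O | starting material
2 | ethyl bromoacetate | CCOC(=O)CBr | starting material
3 | ethyl (4-chloro-2-formyl-6-methoxyphenoxy)acetate | CCOC(=O)COc1c(C=O)cc(Cl)cc1OC | intermediate
4 | ethyl 5-chloro-7-methoxy-1-benzofuran-2-carboxylate | CCOC(=O)c1cc2cc(Cl)cc(OC)c2o1 | intermediate
5 | 5-chloro-7-methoxy-1-benzofuran-2-carboxylic acid | OC(=O)c1cc2cc(Cl)cc(OC)c2o1 | intermediate
6 | 5-chloro-7-methoxy-1-benzofuran | COc1cc(Cl)cc2ccoc12 | intermediate
7 | 2,3-dimethoxyphenol | COc1cccc(O)c1OC | starting material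
8 | 1,2-dimethoxy-3-(methoxymethoxy)benzene | COCOc1cccc(OC)c1OC | intermediate
9 | 2-[3-(methoxymethoxy)-4,5-dimethoxyphenyl]-4,4,5,5-tetramethyl-1,3,2-dioxaborolane | COCOc1cc(B2OC(C)(C)C(C)(C)O2)cc(OC)c1OC | intermediate
10 | allyl acetate | C=CCOC(C)=O | starting material
11 | (5-chloro-7-methoxy-1-benzofuran-2-yl)lithium | [Li]c1cc2cc(Cl)cc(OC)c2o1 | intermediate
12 | lithium (5-chloro-7-methoxy-1-benzofuran-2-yl)[3-(methoxymethoxy)-4,5-dimethoxyphenyl](pinacolato)borate | [Li+].COc1cc(Cl)cc2cc(oc12)[B-]1(c2cc(OCOC)c(OC)c(OC)c2)OC(C)(C)C(C)(C)O1 | intermediate
13 | (2S,3S)-3-allyl-5-chloro-7-methoxy-2-[3-(methoxymethoxy)-4,5-dimethoxyphenyl]-2-(4,4,5,5-tetramethyl-1,3,2-dioxaborolan-2-yl)-2,3-dihydro-1-benzofuran | Clc1cc(OC)c2c(c1)[C@H](CC=C)[C@@](B1OC(C)(C)C(C)(C)O1)(c1cc(OCOC)c(OC)c(OC)c1)O2 | intermediate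
14 | (2S,3S)-3-allyl-5-chloro-7-methoxy-2-[3-(methoxymethoxy)-4,5-dimethoxyphenyl]-2,3-dihydro-1-benzofuran | Clc1cc(OC)c2c(c1)[C@H](CC=C)[C@@H](c1cc(OCOC)c(OC)c(OC)c1)O2 | intermediate
15 | 2-[(2S,3S)-5-chloro-7-methoxy-2-[3-(methoxymethoxy)-4,5-dimethoxyphenyl]-2,3-dihydro-1-benzofuran-3-yl]acetaldehyde | Clc1cc(OC)c2c(c1)[C@H](CC=O)[C@@H](c1cc(OCOC)c(OC)c(OC)c1)O2 | intermediate
16 | (2S,3S)-5-chloro-7-methoxy-2-[3-(methoxymethoxy)-4,5-dimethoxyphenyl]-3-methyl-2,3-dihydro-1-benzofuran | Clc1cc(OC)c2c(c1)[C@H](C)[C@@H](c1cc(OCOC)c(OC)c(OC)c1)O2 | intermediate
17 | 5-[(2S,3S)-5-chloro-7-methoxy-3-methyl-2,3-dihydro-1-benzofuran-2-yl]-2,3-dimethoxyphenol | Clc1cc(OC)c2c(c1)[C@H](C)[C@@H](c1cc(O)c(OC)c(OC)c1)O2 | intermediate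
18 | 4,4,5,5-tetramethyl-2-[(E)-prop-1-en-1-yl]-1,3,2-dioxaborolane | C/C=C/B1OC(C)(C)C(C)(C)O1 | starting material
19 | 5-[(2S,3S)-7-methoxy-3-methyl-5-[(E)-prop-1-en-1-yl]-2,3-dihydro-1-benzofuran-2-yl]-2,3-dimethoxyphenol | C/C=C/c1cc(OC)c2c(c1)[C@H](C)[C@@H](c1cc(O)c(OC)c(OC)c1)O2 | target

## Step count and least certain steps

Total step count: 10.
Longest linear sequence: 8 steps (steps 1, 2, 5, 6, 7, 8, 9, 10 from 1; equally steps 3, 4, 5 to 10 from 7).

**Step 5 (key step, the one step beyond known chemistry).**
- What may go wrong: direct transfer of an aryl group from boron to palladium may win, which amounts to plain allyl–aryl coupling without dearomatisation. The reason is that C3 of a benzofuran boronate is less nucleophilic than C3 of the indole analogue, since oxygen donates less than nitrogen. Facial selectivity may also be lower than for indoles, because the ligand has no N-substituent to read.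
- Fallback (known chemistry, sets out from 9, comes back at 16): the dearomative coupling is given up, and the trans ring is built by palladium-catalysed oxyarylation of a propenylarene with an o-iodophenol, followed by resolution. Suzuki–Miyaura coupling of 9 with (E)-1-bromoprop-1-ene (Pd(PPh3)4, K2CO3, 1,4-dioxane/H2O, 80 °C) gives 1,2-dimethoxy-3-(methoxymethoxy)-5-[(E)-prop-1-en-1-yl]benzene F1. Iodination of commercial 4-chloro-2-methoxyphenol ortho to the hydroxyl group (N-iodosuccinimide, MeCN) gives 4-chloro-2-iodo-6-methoxyphenol F2. Heating F1 and F2 with Pd(OAc)2 and Ag2CO3 in acetone should add the ArPdI species across the alkene, aryl to the methyl-bearing carbon, and then form the C–O bond at the benzylic carbon. This gives the trans-dihydrobenzofuran as the racemate, that is 16 together with its mirror image (2R,3R)-5-chloro-7-methoxy-2-[3-(methoxymethoxy)-4,5-dimethoxyphenyl]-3-methyl-2,3-dihydro-1-benzofuran F3. Preparative chromatography on a chiral stationary phase separates the two, and 16 re-enters at step 9. Steps 6 to 8 fall away; the price is half of the material and the loss of catalytic enantiocontrol.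

**Step 6 (protodeboronation).**
- What may go wrong: stereochemical fidelity at C2 may be lost if the fluoride ate complex releases a free benzylic carbanion, which is protonated from the less hindered face and gives the cis isomer. Heterolysis of the C2–O1 bond from the ate complex, with ring opening, is a second possibility. Both arise because C2 is at once benzylic and α to an aryloxy group.
- Fallback (sets out from 13, comes back at 14): the C–B bond is oxidised (NaBO3·4H2O, THF/H2O, 0 °C). The resulting 2-hydroxy-dihydrobenzofuran opens to the keto phenol (2S)-2-(5-chloro-2-hydroxy-3-methoxyphenyl)-1-[3-(methoxymethoxy)-4,5-dimethoxyphenyl]pent-4-en-1-one F4. Because its α-stereocentre can epimerise, F4 is reduced at once (NaBH4, MeOH, −20 °C) to (2S)-2-(5-chloro-2-hydroxy-3-methoxyphenyl)-1-[3-(methoxymethoxy)-4,5-dimethoxyphenyl]pent-4-en-1-ol F5, as either C1 epimer. Acid-catalysed cyclodehydration (cat. TsOH, CH2Cl2, 0 °C) through the ring B benzylic cation then closes O1–C2 under thermodynamic control to the trans compound 14, with C3 as the controlling centre. If the methoxymethyl ether is lost, it is put back with MOMCl and iPr2NEt.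

**Step 8 (decarbonylation).**
- What may go wrong: β-hydride elimination from the RCH2–Rh(H)(CO)Cl(PPh3)2 intermediate may compete with C–H reductive elimination. This would give a 3-methylene compound that aromatises to the 3-methylbenzofuran and destroys both stereocentres. Conversion may also be slow, since the stoichiometric complex ends as an inert carbonyl complex.
- Fallback (sets out from 15, comes back at 16): a radical decarboxylation replaces the metal-mediated decarbonylation. Pinnick oxidation (NaClO2, NaH2PO4, 2-methylbut-2-ene, t-BuOH/H2O) gives 2-[(2S,3S)-5-chloro-7-methoxy-2-[3-(methoxymethoxy)-4,5-dimethoxyphenyl]-2,3-dihydro-1-benzofuran-3-yl]acetic acid F6. Coupling with 1-hydroxypyridine-2(1H)-thione (DCC, DMAP, CH2Cl2, dark) gives the thiohydroxamate ester 2-thioxopyridin-1(2H)-yl 2-[(2S,3S)-5-chloro-7-methoxy-2-[3-(methoxymethoxy)-4,5-dimethoxyphenyl]-2,3-dihydro-1-benzofuran-3-yl]acetate F7. Barton reductive decarboxylation (t-BuSH, visible light, benzene, rt) should then give 16; the thiol traps the primary radical faster than it can rearrange.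

**Step 10 (propenyl coupling).**
- What may go wrong: oxidative addition into the electron-rich C5–Cl bond (para to O1) may be slow, so that protodeboronation of 18 competes. The phenoxide of ring B may also bind palladium and retard the cycle.
- Fallback (sets out from 16, comes back at 19): the order of the last two operations is reversed, so that no phenoxide is present during coupling. Coupling of 16 with 18 under the conditions of step 10 gives (2S,3S)-7-methoxy-2-[3-(methoxymethoxy)-4,5-dimethoxyphenyl]-3-methyl-5-[(E)-prop-1-en-1-yl]-2,3-dihydro-1-benzofuran F8. Its methoxymethyl ether is then removed without protic acid (TMSOTf, 2,2'-bipyridyl, CH2Cl2, 0 °C; then H2O), which the propenylarene should tolerate, to give 19.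

## Further compounds

F1 | step 5 | 1,2-dimethoxy-3-(methoxymethoxy)-5-[(E)-prop-1-en-1-yl]benzene | C/C=C/c1cc(OCOC)c(OC)c(OC)c1
F2 | step 5 | 4-chloro-2-iodo-6-methoxyphenol | COc1cc(Cl)cc(I)c1O
F3 | step 5 | (2R,3R)-5-chloro-7-methoxy-2-[3-(methoxymethoxy)-4,5-dimethoxyphenyl]-3-methyl-2,3-dihydro-1-benzofuran | Clc1cc(OC)c2c(c1)[C@@H](C)[C@H](c1cc(OCOC)c(OC)c(OC)c1)O2
F4 | step 6 | (2S)-2-(5-chloro-2-hydroxy-3-methoxyphenyl)-1-[3-(methoxymethoxy)-4,5-dimethoxyphenyl]pent-4-en-1-one | Oc1c(OC)cc(Cl)cc1[C@H](CC=C)C(=O)c1cc(OCOC)c(OC)c(OC)c1
F5 | step 6 | (2S)-2-(5-chloro-2-hydroxy-3-methoxyphenyl)-1-[3-(methoxymethoxy)-4,5-dimethoxyphenyl]pent-4-en-1-ol (either C1 epimer) | Oc1c(OC)cc(Cl)cc1[C@H](CC=C)C(O)c1cc(OCOC)c(OC)c(OC)c1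
F6 | step 8 | 2-[(2S,3S)-5-chloro-7-methoxy-2-[3-(methoxymethoxy)-4,5-dimethoxyphenyl]-2,3-dihydro-1-benzofuran-3-yl]acetic acid | Clc1cc(OC)c2c(c1)[C@H](CC(O)=O)[C@@H](c1cc(OCOC)c(OC)c(OC)c1)O2
F7 | step 8 | 2-thioxopyridin-1(2H)-yl 2-[(2S,3S)-5-chloro-7-methoxy-2-[3-(methoxymethoxy)-4,5-dimethoxyphenyl]-2,3-dihydro-1-benzofuran-3-yl]acetate | Clc1cc(OC)c2c(c1)[C@H](CC(=O)ON1C=CC=CC1=S)[C@@H](c1cc(OCOC)c(OC)c(OC)c1)O2
F8 | step 10 | (2S,3S)-7-methoxy-2-[3-(methoxymethoxy)-4,5-dimethoxyphenyl]-3-methyl-5-[(E)-prop-1-en-1-yl]-2,3-dihydro-1-benzofuran | C/C=C/c1cc(OC)c2c(c1)[C@H](C)[C@@H](c1cc(OCOC)c(OC)c(OC)c1)O2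
A1 | alternative 1 | (2S,3S)-2-(4,5-dimethoxy-3-triisopropylsilyloxyphenyl)-7-methoxy-3-methyl-2,3-dihydro-1-benzofuran-5-ol | Oc1cc(OC)c2c(c1)[C@H](C)[C@@H](c1cc(O[Si](C(C)C)(C(C)C)C(C)C)c(OC)c(OC)c1)O2
A2 | alternative 1 | pentacarbonyl[{[(1S,2S)-1-(4,5-dimethoxy-3-triisopropylsilyloxyphenyl)-2-methylbut-3-yn-1-yl]oxy}(1-methoxyethenyl)methylidene]chromium | C#C[C@H](C)[C@@H](c1cc(O[Si](C(C)C)(C(C)C)C(C)C)c(OC)c(OC)c1)OC(C(OC)=C)=[Cr](=C=O)(=C=O)(=C=O)(=C=O)=C=O
A3 | alternative 2 | methyl (2S,3S)-2-[3-(benzyloxy)-4,5-dimethoxyphenyl]-5-bromo-7-methoxy-2,3-dihydro-1-benzofuran-3-carboxylate | Brc1cc(OC)c2c(c1)[C@H](C(=O)OC)[C@@H](c1cc(OCc3ccccc3)c(OC)c(OC)c1)O2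
A4 | alternative 2 | (2S)-2-[3-(benzyloxy)-4,5-dimethoxyphenyl]-6-bromo-8-methoxy-2,3-dihydro-4H-chromen-4-one | O=C1C[C@@H](c2cc(OCc3ccccc3)c(OC)c(OC)c2)Oc2c(OC)cc(Br)cc12
A5 | alternative 3 | (4R,5R)-2-[(1R,2R)-2-[5-chloro-3-methoxy-2-(methoxymethoxy)phenyl]-1-[3-(methoxymethoxy)-4,5-dimethoxyphenyl]propyl]-4,5-dicyclohexyl-1,3,2-dioxaborolane | Clc1cc(OC)c(OCOC)c(c1)[C@H](C)[C@@H](B1O[C@H](C2CCCCC2)[C@@H](C2CCCCC2)O1)c1cc(OCOC)c(OC)c(OC)c1
A6 | alternative 3 | (4R,5R)-2-[(1S)-1-[5-chloro-3-methoxy-2-(methoxymethoxy)phenyl]ethyl]-4,5-dicyclohexyl-1,3,2-dioxaborolane | Clc1cc(OC)c(OCOC)c(c1)[C@H](C)B1O[C@H](C2CCCCC2)[C@@H](C2CCCCC2)O1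
A7 | alternative 3 | [3-(methoxymethoxy)-4,5-dimethoxyphenyl]magnesium bromide | COCOc1cc([Mg]Br)cc(OC)c1OC
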